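**Retrosynthetic overview**
- The target is reached from its ring B benzyl ether by a final debenzylation; the diaryl ether C–O bond is never made by an arylation.
- The strategy rests on ring A (C1' aryloxy, C2' OMe, C5' Br), in which OMe is para to Br and ortho to the ether oxygen. Ring A is cut at C2'–C3' and C1'–C6' into 5-bromo-2-pyrone (C3' to C6', Br on C5') and the trimethylsilyl ketene acetal of the ring B aryloxyacetate (C2' with OMe, C1' with the ether oxygen).
- The ketene acetal comes from methyl bromoacetate and 2-(benzyloxy)-4,6-dibromophenol, itself made from 2-(benzyloxy)phenol by bromination ortho and para to the free OH. The bromopyrone comes from coumalic acid.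
- Ring order: ring B is bought with the starting phenol; ring A is the only ring built, by [4+2] cycloaddition, loss of CO2 and loss of trimethylsilanol.

Key step: step 5

Remark: the target has no stereocentre. Locants used below: ring B C1 (ether O), C2 (OH), C4 and C6 (Br); ring A C1' (ether O), C2' (OMe), C5' (Br).

Step 1
Reactants: 1 coumalic acid (2-oxo-2H-pyran-5-carboxylic acid)
Product: 2 5-bromo-2H-pyran-2-one
Conditions: NBS (1.1 equiv), LiOAc (1.1 equiv), MeCN–H2O, rt
Reagents that add atoms: N-bromosuccinimide, O=C1CCC(=O)N1Br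
Why: Ionic bromodecarboxylation: the carboxylate sits on C5, the nucleophilic β-carbon of the ring enol ether (O1–C6=C5), so ipso attack of bromine followed by loss of CO2 should restore the pyrone, and a single equivalent of NBS holds back a second bromination at C3.

Step 2
Reactants: 3 2-(benzyloxy)phenol
Product: 4 2-(benzyloxy)-4,6-dibromophenol
Conditions: Br2 (2.1 equiv), NaOAc (2.5 equiv), AcOH, 15 °C to rt
Reagents that add atoms: bromine, BrBr
Why: Electrophilic aromatic bromination in which the free hydroxyl outweighs the benzyloxy group and directs bromine first para and then ortho to itself, while the acetate buffer keeps HBr from cleaving the benzyl ether.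

Step 3
Reactants: 4 2-(benzyloxy)-4,6-dibromophenol; 5 methyl bromoacetate
Product: 6 methyl 2-[2-(benzyloxy)-4,6-dibromophenoxy]acetate
Conditions: K2CO3 (1.5 equiv), acetone, reflux
Reagents that add atoms: none
Why: Williamson ether synthesis; the acidic, hindered phenoxide should still displace bromide readily from the unhindered, activated α-bromo ester, which forms the future diaryl ether C–O bond as a simple alkylation.

Step 4
Reactants: 6 methyl 2-[2-(benzyloxy)-4,6-dibromophenoxy]acetate
Product: 7 (Z)-2-[2-(benzyloxy)-4,6-dibromophenoxy]-1-methoxy-1-(trimethylsilyloxy)ethene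
Conditions: LiN(SiMe3)2 (1.15 equiv), THF, −78 °C; Me3SiCl (1.5 equiv), −78 °C to rt; evaporation, pentane, filtration under argon, used crude
Reagents that add atoms: chlorotrimethylsilane, C[Si](C)(C)Cl
Why: Enolisation of the α-aryloxy ester and O-silylation of the lithium enolate, as in the first stage of an Ireland–Claisen sequence; chelation of lithium by the aryloxy oxygen should favour the Z isomer (the geometry is of no consequence later), and the amide base is too weak to metalate the ring B C5–H between the two bromines.

Step 5
Reactants: 2 5-bromo-2H-pyran-2-one; 7 (Z)-2-[2-(benzyloxy)-4,6-dibromophenoxy]-1-methoxy-1-(trimethylsilyloxy)ethene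
Product: 10 1-(benzyloxy)-3,5-dibromo-2-(5-bromo-2-methoxyphenoxy)benzene, via bridged lactone cycloadduct 8 (not isolated), via cyclohexadiene mixed ketal 9 (not isolated)
Conditions: 7 (1.5 equiv), iPr2NEt (0.1 equiv), dry o-xylene, sealed tube, 100 °C then 145 °C
Reagents that add atoms: none
Why: The electron-rich C=C bond of 7 should add across C3 and C6 of the electron-poor diene 2 in a concerted but asynchronous inverse-electron-demand Diels–Alder reaction, the closest known reaction type being the cycloaddition of 2-pyrones with ketene acetals, 1,1,2-trialkoxyethenes and silyl enol ethers that ends in loss of CO2 and aromatisation. Ring A is closed by this intermolecular [4+2] cycloaddition, the aryloxy-bearing carbon of 7 bonding to C6 (C1'–C6') and the acetal carbon to C3 (C2'–C3') to give bridged lactone 8, which at the higher temperature extrudes CO2 by retro-[4+2] to give diene 9. In 9 the mixed ketal carbon ionises to a methoxy-substituted arenium ion and the proton on the neighbouring aryloxy-bearing carbon is then lost, so that trimethylsilanol leaves and the anisole remains. The four stereocentres of 8 (two remain in 9) are transient and vanish on aromatisation, so that endo/exo and facial selectivity are of no account and no stereocentre is set. The regioselectivity that is needed follows from the polarisation of both partners: the carbon β to the two acetal oxygens is the nucleophilic end of 7 despite its own aryloxy group, and C6 is the vinylogous acceptor end of the pyrone, which puts Br para to OMe and meta to the ether oxygen. The chemoselectivity that is needed in the elimination is favoured by dry, amine-buffered conditions, under which silanolate is the better leaving group and methoxy the better donor to the cation, whereas the aryloxy group cannot be expelled in an aromatising step because the ketal carbon next to it carries no hydrogen.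

Step 6
Reactants: 10 1-(benzyloxy)-3,5-dibromo-2-(5-bromo-2-methoxyphenoxy)benzene
Product: 11 3,5-dibromo-2-(5-bromo-2-methoxyphenoxy)phenol (target)
Conditions: BCl3 (2 equiv), C6HMe5 (3 equiv), CH2Cl2, −78 °C; then H2O
Reagents that add atoms: none
Why: Lewis-acid debenzylation in which BCl3 activates the benzylic C–O bond and pentamethylbenzene captures the benzyl cation by Friedel–Crafts alkylation, so that ring A is not C-benzylated; at −78 °C the aryl methyl ether and the three C–Br bonds, which hydrogenolysis would endanger, should remain.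

**Compound list**
1 | coumalic acid (2-oxo-2H-pyran-5-carboxylic acid) | OC(=O)c1ccc(=O)oc1 | starting material
2 | 5-bromo-2H-pyran-2-one | O=c1ccc(Br)co1 | intermediate
3 | 2-(benzyloxy)phenol | Oc1ccccc1OCc1ccccc1 | starting material
4 | 2-(benzyloxy)-4,6-dibromophenol | Oc1c(OCc2ccccc2)cc(Br)cc1Br | intermediate
5 | methyl bromoacetate | COC(=O)CBr | starting material
6 | methyl 2-[2-(benzyloxy)-4,6-dibromophenoxy]acetate | COC(=O)COc1c(OCc2ccccc2)cc(Br)cc1Br | intermediate
7 | (Z)-2-[2-(benzyloxy)-4,6-dibromophenoxy]-1-methoxy-1-(trimethylsilyloxy)ethene | CO/C(O[Si](C)(C)C)=C/Oc1c(OCc2ccccc2)cc(Br)cc1Br | intermediate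
8 | 7-[2-(benzyloxy)-4,6-dibromophenoxy]-6-bromo-8-methoxy-8-(trimethylsilyloxy)-2-oxabicyclo[2.2.2]oct-5-en-3-one (racemic, mixture of diastereomers) | O=C1OC2C(Oc3c(OCc4ccccc4)cc(Br)cc3Br)C(OC)(O[Si](C)(C)C)C1C=C2Br | intermediate
9 | 6-[2-(benzyloxy)-4,6-dibromophenoxy]-2-bromo-5-methoxy-5-(trimethylsilyloxy)cyclohexa-1,3-diene (racemic, mixture of diastereomers) | COC1(O[Si](C)(C)C)C=CC(Br)=CC1Oc1c(OCc2ccccc2)cc(Br)cc1Br | intermediate
10 | 1-(benzyloxy)-3,5-dibromo-2-(5-bromo-2-methoxyphenoxy)benzene | COc1ccc(Br)cc1Oc1c(OCc2ccccc2)cc(Br)cc1Br | intermediate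
11 | 3,5-dibromo-2-(5-bromo-2-methoxyphenoxy)phenol | COc1ccc(Br)cc1Oc1c(O)cc(Br)cc1Br | target

**Step count**
Total step count: 6. Longest linear sequence: 5 steps (steps 2, 3, 4, 5, 6).

**Steps most likely to fail**

Step 5. The cycloaddition to the only moderately electron-poor bromopyrone may be sluggish. Compound 7 may be lost beforehand by hydrolysis or by thermal migration of silicon from oxygen to carbon. Aromatisation may also proceed partly by loss of methanol in place of silanol. The fallback makes the diaryl ether by nucleophilic aromatic substitution and installs the methoxy group afterwards. It sets out from 4. With 4-bromo-2-fluorobenzaldehyde and K2CO3 in DMF at 90 °C, 4 should displace the fluoride ortho to the formyl group, leaving the bromide, to give 4-bromo-2-[2-(benzyloxy)-4,6-dibromophenoxy]benzaldehyde F1. Baeyer–Villiger oxidation with mCPBA in CH2Cl2 should give 4-bromo-2-[2-(benzyloxy)-4,6-dibromophenoxy]phenyl formate F2. K2CO3 in MeOH should cleave this to 4-bromo-2-[2-(benzyloxy)-4,6-dibromophenoxy]phenol F3. Methylation with MeI and K2CO3 in acetone comes back to the route at 10. F3 is also what step 5 would leave after work-up wherever methanol had been expelled, so such material can be methylated in the same way.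

Step 1. Bromination may run on at C3 to the dibromopyrone, and the pyrone ring may open in the aqueous medium, so that little 2 is obtained. The fallback keeps the carboxyl carbon through the cycloaddition and exchanges it for bromine on the finished arene. It sets out from 1. Fischer esterification (MeOH, H2SO4) gives methyl coumalate (methyl 2-oxo-2H-pyran-5-carboxylate) F4, a more electron-poor diene. Under the conditions of step 5, F4 and 7 should react with the same regiochemistry through the bridged lactone methyl 7-[2-(benzyloxy)-4,6-dibromophenoxy]-8-methoxy-3-oxo-8-(trimethylsilyloxy)-2-oxabicyclo[2.2.2]oct-5-ene-6-carboxylate F5 and the diene methyl 3-[2-(benzyloxy)-4,6-dibromophenoxy]-4-methoxy-4-(trimethylsilyloxy)cyclohexa-1,5-diene-1-carboxylate F6. The product should be methyl 3-[2-(benzyloxy)-4,6-dibromophenoxy]-4-methoxybenzoate F7. LiOH in THF–H2O, then aqueous HCl, gives 3-[2-(benzyloxy)-4,6-dibromophenoxy]-4-methoxybenzoic acid F8. Decarboxylative ipso-bromination of this 4-methoxybenzoic acid (Bu4NBr3, K3PO4, MeCN, 100 °C) should come back to the route at 10.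

Step 4. The ester enolate may be silylated on carbon or may condense with unreacted ester, and the labile trimethylsilyl ketene acetal may hydrolyse during isolation. The fallback generates the dienophile without enolate chemistry from a bench-stable orthoester. It sets out from 4. Alkylation with bromoacetonitrile (K2CO3, acetone, reflux) gives 2-[2-(benzyloxy)-4,6-dibromophenoxy]acetonitrile F9. Pinner reaction (HCl gas, MeOH 1.1 equiv, Et2O, 0 °C) gives methyl 2-[2-(benzyloxy)-4,6-dibromophenoxy]acetimidate hydrochloride F10. Stirring with MeOH at rt gives the orthoester 1-(benzyloxy)-3,5-dibromo-2-(2,2,2-trimethoxyethoxy)benzene F11. F11 is then heated with 2 and a catalytic amount of pivalic acid in o-xylene at 150 °C with removal of methanol. It should lose methanol to the ketene acetal 1-(benzyloxy)-3,5-dibromo-2-(2,2-dimethoxyethenyloxy)benzene F12. F12 should add to 2 as in step 5, through the bridged lactone 7-[2-(benzyloxy)-4,6-dibromophenoxy]-6-bromo-8,8-dimethoxy-2-oxabicyclo[2.2.2]oct-5-en-3-one F13 and the diene 6-[2-(benzyloxy)-4,6-dibromophenoxy]-2-bromo-5,5-dimethoxycyclohexa-1,3-diene F14. F14 can aromatise only by loss of methanol, which comes back to the route at 10.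

**Further compounds**
F1 | step 5 | 4-bromo-2-[2-(benzyloxy)-4,6-dibromophenoxy]benzaldehyde | O=Cc1ccc(Br)cc1Oc1c(OCc2ccccc2)cc(Br)cc1Br
F2 | step 5 | 4-bromo-2-[2-(benzyloxy)-4,6-dibromophenoxy]phenyl formate | O=COc1ccc(Br)cc1Oc1c(OCc2ccccc2)cc(Br)cc1Br
F3 | step 5 | 4-bromo-2-[2-(benzyloxy)-4,6-dibromophenoxy]phenol | Oc1ccc(Br)cc1Oc1c(OCc2ccccc2)cc(Br)cc1Br
F4 | step 1 | methyl coumalate (methyl 2-oxo-2H-pyran-5-carboxylate) | COC(=O)c1ccc(=O)oc1
F5 | step 1 | methyl 7-[2-(benzyloxy)-4,6-dibromophenoxy]-8-methoxy-3-oxo-8-(trimethylsilyloxy)-2-oxabicyclo[2.2.2]oct-5-ene-6-carboxylate (racemic, mixture of diastereomers) | O=C1OC2C(Oc3c(OCc4ccccc4)cc(Br)cc3Br)C(OC)(O[Si](C)(C)C)C1C=C2C(=O)OC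
F6 | step 1 | methyl 3-[2-(benzyloxy)-4,6-dibromophenoxy]-4-methoxy-4-(trimethylsilyloxy)cyclohexa-1,5-diene-1-carboxylate (racemic, mixture of diastereomers) | COC(=O)C1=CC(Oc2c(OCc3ccccc3)cc(Br)cc2Br)C(OC)(O[Si](C)(C)C)C=C1
F7 | step 1 | methyl 3-[2-(benzyloxy)-4,6-dibromophenoxy]-4-methoxybenzoate | COC(=O)c1ccc(OC)c(Oc2c(OCc3ccccc3)cc(Br)cc2Br)c1
F8 | step 1 | 3-[2-(benzyloxy)-4,6-dibromophenoxy]-4-methoxybenzoic acid | OC(=O)c1ccc(OC)c(Oc2c(OCc3ccccc3)cc(Br)cc2Br)c1
F9 | step 4 | 2-[2-(benzyloxy)-4,6-dibromophenoxy]acetonitrile | N#CCOc1c(OCc2ccccc2)cc(Br)cc1Br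
F10 | step 4 | methyl 2-[2-(benzyloxy)-4,6-dibromophenoxy]acetimidate hydrochloride | COC(=[NH2+])COc1c(OCc2ccccc2)cc(Br)cc1Br.[Cl-]
F11 | step 4 | 1-(benzyloxy)-3,5-dibromo-2-(2,2,2-trimethoxyethoxy)benzene | COC(OC)(OC)COc1c(OCc2ccccc2)cc(Br)cc1Br
F12 | step 4 | 1-(benzyloxy)-3,5-dibromo-2-(2,2-dimethoxyethenyloxy)benzene | COC(OC)=COc1c(OCc2ccccc2)cc(Br)cc1Br
F13 | step 4 | 7-[2-(benzyloxy)-4,6-dibromophenoxy]-6-bromo-8,8-dimethoxy-2-oxabicyclo[2.2.2]oct-5-en-3-one (racemic, mixture of diastereomers) | O=C1OC2C(Oc3c(OCc4ccccc4)cc(Br)cc3Br)C(OC)(OC)C1C=C2Br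
F14 | step 4 | 6-[2-(benzyloxy)-4,6-dibromophenoxy]-2-bromo-5,5-dimethoxycyclohexa-1,3-diene (racemic) | COC1(OC)C=CC(Br)=CC1Oc1c(OCc2ccccc2)cc(Br)cc1Br
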